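With the chain numbered from the furyl carbinol (C1), the C5 hydroxyl lies homoallylic to the E-trisubstituted C7=C8 alkene, so O–C5–C6–C7=C8 can be folded back into a 2,3-dihydrofuran ring. Everything rests on the C8–C9 disconnection. In a copper-mediated 1,2-metalate rearrangement, homogeranyl (C9–C17) migrates from copper to metalated C8, expelling the ring oxygen with inversion, and MeI caps the resulting alkenylcuprate. One operation joins three components, forms C8–C9 and C8–CH3, fixes the 7E geometry and releases the C5 alcohol. The precursor is an enantiopure 5-stannyl-2-alkenyl-2,3-dihydrofuran already carrying the furan, the 3E alkene and both stereocentres.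

Key step: step 8

Remark: atoms are numbered C1 (furyl carbinol) to C17 along the chain, and the target is (1S,3E,5R,7E,11E).
Assumption: the sense of induction in steps 3 and 6 is assigned by analogy with aromatic and conjugated aldehydes under the same catalysts.

Step 1
Reactants: 1 geranyl bromide; 2 thioanisole
Product: 4 homogeranyl phenyl sulfide, via (phenylthio)methyllithium 3 (not isolated)
Conditions: 2, n-BuLi, DABCO, THF, 0 °C; then 1, −78 °C → rt
Reagents that add atoms: none
Why: Corey–Seebach α-lithiation of thioanisole followed by SN2 alkylation of the primary allylic bromide adds the one carbon that becomes C9 and leaves the E alkene untouched.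

Step 2
Reactants: 4 homogeranyl phenyl sulfide
Product: 6 homogeranyl iodide, via sulfonium iodide 5 (not isolated)
Conditions: MeI (excess), NaI, DMF, 75 °C, dark
Reagents that add atoms: iodomethane, CI; sodium iodide, [Na+].[I-]
Why: Corey–Jautelat sulfide-to-iodide exchange, in which S-methylation gives sulfonium salt 5, iodide attack at its methyl group is degenerate, and SN2 attack at the unhindered primary C9 releases thioanisole.

Step 3
Reactants: 7 furan-3-carbaldehyde; 8 allyltributylstannane
Product: 10 (1S)-1-(furan-3-yl)but-3-en-1-ol, via stannyl ether 9 (not isolated)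
Conditions: (S)-BINOL (20 mol %), Ti(OiPr)4 (10 mol %), 4 Å MS, CH2Cl2, −20 °C; aq NaHCO3
Reagents that add atoms: none
Why: Keck asymmetric allylation, in which the (S)-BINOL–Ti(IV) Lewis acid shields the Re face of the aldehyde so that the allylstannane adds to the Si face (open SE2' transition state) and sets C1 as S.

Step 4
Reactants: 10 (1S)-1-(furan-3-yl)but-3-en-1-ol
Product: 11 TBS ether of 10
Conditions: TBSCl, imidazole, DMF, rt
Reagents that add atoms: tert-butyldimethylsilyl chloride, CC(C)(C)[Si](C)(C)Cl
Why: Standard imidazole-promoted silylation masks the acidic C1 hydroxyl against the organometallic reagents of step 8 without touching the stereocentre.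

Step 5
Reactants: 11 TBS ether; 12 methacrolein
Product: 13 (2E,5S)-5-(tert-butyldimethylsilyloxy)-5-(furan-3-yl)-2-methylpent-2-enal
Conditions: Hoveyda–Grubbs II (5 mol %), 12 (excess), CH2Cl2, 40 °C
Reagents that add atoms: none
Why: Olefin cross metathesis between a type I terminal alkene and the electron-poor 1,1-disubstituted methacrolein is selective for the cross product and should give the thermodynamically preferred E enal (the future 3E alkene).

Step 6
Reactants: 13 enal; 14 allenylboronic acid pinacol ester
Product: 16 (4R,5E,8S)-8-(tert-butyldimethylsilyloxy)-8-(furan-3-yl)-5-methyloct-5-en-1-yn-4-ol, via pinacol borate 15 (not isolated)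
Conditions: (R)-TRIP phosphoric acid (10 mol %), 4 Å MS, toluene, −20 °C; aq NaHCO3
Reagents that add atoms: none
Why: Chiral phosphoric acid-catalysed allenylboration (SE2' propargylation through a closed six-membered transition state), in which the (R)-TRIP pocket exposes the Re face of the enal and sets C5 as R under catalyst control because the C1 stereocentre is remote.

Step 7
Reactants: 16 alkynol
Product: 17 tributyl{(5R)-5-[(2E,5S)-5-(tert-butyldimethylsilyloxy)-5-(furan-3-yl)pent-2-en-2-yl]-4,5-dihydrofuran-2-yl}stannane
Conditions: Mo(CO)6 (25 mol %), Et3N, Et2O, hν (350 nm); then 16, Bu3SnOTf, rt; Et3N-deactivated SiO2, kept below 30 °C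
Reagents that add atoms: tributyltin triflate, CCCC[Sn](CCCC)(CCCC)OS(=O)(=O)C(F)(F)F
Why: McDonald alkynol endo-cycloisomerisation in its stannylative form, in which the terminal alkyne rearranges to a molybdenum vinylidene, the C5 hydroxyl adds to its electrophilic carbon (net 5-endo closure) and the anionic alkenylmolybdenum is trapped by Bu3Sn+ instead of H+, which installs the C8 metal handle without a base strong enough to deprotonate the furan and leaves C5 untouched.

Step 8
Reactants: 6 homogeranyl iodide (2 equiv); 17 stannyl dihydrofuran (1 equiv)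
Product: 23 (1S,3E,5R,7E,11E)-1-(tert-butyldimethylsilyloxy)-1-(furan-3-yl)-4,8,12,16-tetramethylheptadeca-3,7,11,15-tetraen-5-ol, via homogeranyllithium 18 (not isolated), via lithium dihomogeranylcuprate 19 (not isolated), via lithiated dihydrofuran 20 (not isolated), via mixed cuprate 21 (not isolated), via alkenylcuprate 22 (not isolated)
Conditions: 6, t-BuLi (2 equiv per iodide), Et2O–pentane, −78 °C; CuBr·SMe2 (1 equiv), Et2O–Me2S, −78 → −30 °C; separately 17, n-BuLi (1 equiv), THF, −78 °C, 15 min, cannulated into the cuprate; −78 °C → rt; MeI (excess), 0 °C → rt; aq NH4Cl/NH3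
Reagents that add atoms: iodomethane, CI
Why: Tin–lithium exchange at −78 °C should give the C8-lithiated dihydrofuran 20 faster than any organolithium present can deprotonate the furan α-positions, and its union with homocuprate 19 gives mixed cuprate 21. On warming, one homogeranyl ligand migrates from copper to C8 anti to the C8–O bond (1,2-metalate rearrangement), forming C8–C9 with inversion at the alkenyl carbon while the ring oxygen leaves as the C5 lithium alkoxide. The closest known reaction type is the copper-mediated 1,2-metalate rearrangement of 5-lithio-2,3-dihydrofurans with alkylcuprates followed by alkyl halide capture, established for the iterative assembly of E-trisubstituted isoprenoid chains from homoallylic lithium reagents. No ring is closed (the temporary dihydrofuran is opened) and no stereocentre is created, since C5 keeps its configuration because only the C8(sp2)–O bond breaks, and C1 is remote. The 7E geometry is stereospecific, because invertive migration places C9 trans and copper cis to C6, and methylation of alkenylcuprate 22 with MeI proceeds with retention. The step needs chemoselective metalation (secured by the C8–Sn bond), a single migrating group (both transferable ligands on copper are homogeranyl) and C- over O-methylation (soft cuprate against a hard lithium alkoxide in ethereal solvent).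

Step 9
Reactants: 23 C1 silyl ether
Product: 24 (1S,3E,5R,7E,11E)-1-(furan-3-yl)-4,8,12,16-tetramethylheptadeca-3,7,11,15-tetraene-1,5-diol (target)
Conditions: TBAF, THF, 0 °C → rt
Reagents that add atoms: none
Why: Fluoride-induced cleavage of the Si–O bond under non-acidic conditions spares the ionisable furylic and allylic carbinols and all four alkenes.

Compound list
1 | geranyl bromide, (2E)-1-bromo-3,7-dimethylocta-2,6-diene | CC(C)=CCC/C(C)=C/CBr | starting material
2 | thioanisole (methyl phenyl sulfide) | CSc1ccccc1 | starting material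
3 | (phenylthio)methyllithium | [Li]CSc1ccccc1 | intermediate
4 | homogeranyl phenyl sulfide, [(3E)-4,8-dimethylnona-3,7-dien-1-yl](phenyl)sulfane | CC(C)=CCC/C(C)=C/CCSc1ccccc1 | intermediate
5 | [(3E)-4,8-dimethylnona-3,7-dien-1-yl](methyl)(phenyl)sulfonium iodide | CC(C)=CCC/C(C)=C/CC[S+](C)c1ccccc1.[I-] | intermediate
6 | homogeranyl iodide, (3E)-1-iodo-4,8-dimethylnona-3,7-diene | CC(C)=CCC/C(C)=C/CCI | intermediate
7 | furan-3-carbaldehyde | O=Cc1ccoc1 | starting material
8 | allyltributylstannane | C=CC[Sn](CCCC)(CCCC)CCCC | starting material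
9 | tributylstannyl ether of 10 | C=CC[C@H](O[Sn](CCCC)(CCCC)CCCC)c1ccoc1 | intermediate
10 | (1S)-1-(furan-3-yl)but-3-en-1-ol | C=CC[C@H](O)c1ccoc1 | intermediate
11 | tert-butyl{[(1S)-1-(furan-3-yl)but-3-en-1-yl]oxy}dimethylsilane | C=CC[C@H](O[Si](C)(C)C(C)(C)C)c1ccoc1 | intermediate
12 | methacrolein | C=C(C)C=O | starting material
13 | (2E,5S)-5-(tert-butyldimethylsilyloxy)-5-(furan-3-yl)-2-methylpent-2-enal | O=C/C(C)=C/C[C@H](O[Si](C)(C)C(C)(C)C)c1ccoc1 | intermediate
14 | allenylboronic acid pinacol ester | C=C=CB1OC(C)(C)C(C)(C)O1 | starting material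
15 | pinacol borate of alkynol 16 | C#CC[C@@H](OB1OC(C)(C)C(C)(C)O1)/C(C)=C/C[C@H](O[Si](C)(C)C(C)(C)C)c1ccoc1 | intermediate
16 | (4R,5E,8S)-8-(tert-butyldimethylsilyloxy)-8-(furan-3-yl)-5-methyloct-5-en-1-yn-4-ol | C#CC[C@@H](O)/C(C)=C/C[C@H](O[Si](C)(C)C(C)(C)C)c1ccoc1 | intermediate
17 | (5R)-5-alkenyl-2-tributylstannyl-4,5-dihydrofuran (ring atoms O, C5, C6, C7, C8 of the target; Sn on C8) | CCCC[Sn](CCCC)(CCCC)C1=CC[C@@H](O1)/C(C)=C/C[C@H](O[Si](C)(C)C(C)(C)C)c1ccoc1 | intermediate
18 | homogeranyllithium | CC(C)=CCC/C(C)=C/CC[Li] | intermediate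
19 | lithium dihomogeranylcuprate | [Li+].CC(C)=CCC/C(C)=C/CC[Cu-]CC/C=C(\C)CCC=C(C)C | intermediate
20 | C8-lithiated dihydrofuran | [Li]C1=CC[C@@H](O1)/C(C)=C/C[C@H](O[Si](C)(C)C(C)(C)C)c1ccoc1 | intermediate
21 | dilithium dihomogeranyl(dihydrofuranyl)cuprate | [Li+].[Li+].CC(C)=CCC/C(C)=C/CC[Cu-2](CC/C=C(\C)CCC=C(C)C)C1=CC[C@@H](O1)/C(C)=C/C[C@H](O[Si](C)(C)C(C)(C)C)c1ccoc1 | intermediate
22 | ring-opened alkenyl(homogeranyl)cuprate C5 lithium alkoxide (Cu on C8, cis to C6) | [Li+].[Li+].CC(C)=CCC/C(C)=C/CC/C([Cu-]CC/C=C(\C)CCC=C(C)C)=C/C[C@@H]([O-])/C(C)=C/C[C@H](O[Si](C)(C)C(C)(C)C)c1ccoc1 | intermediate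
23 | (1S,3E,5R,7E,11E)-1-(tert-butyldimethylsilyloxy)-1-(furan-3-yl)-4,8,12,16-tetramethylheptadeca-3,7,11,15-tetraen-5-ol | CC(C)=CCC/C(C)=C/CC/C(C)=C/C[C@@H](O)/C(C)=C/C[C@H](O[Si](C)(C)C(C)(C)C)c1ccoc1 | intermediate
24 | (1S,3E,5R,7E,11E)-1-(furan-3-yl)-4,8,12,16-tetramethylheptadeca-3,7,11,15-tetraene-1,5-diol | CC(C)=CCC/C(C)=C/CC/C(C)=C/C[C@@H](O)/C(C)=C/C[C@H](O)c1ccoc1 | target

Total step count: 9
Longest linear sequence: 7 (steps 3–9, from furan-3-carbaldehyde)

Steps most likely to fail

Step 8. Three things may erode the coupling: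
- proton transfer from the furan α-positions to the lithiated enol ether
- incomplete ligand migration before thermal decay of the cuprate
- coupling of the wrong copper ligand during methylation

The fallback makes the same C8–C9 bond by sp3–sp2 Negishi cross-coupling. It sets out from 16 and 6 and comes back at 24. The C5 hydroxyl of 16 is silylated (TESCl, imidazole) to the C5 triethylsilyl ether F1. The terminal alkyne is deprotonated (n-BuLi, 1 equiv, −78 °C) and methylated with MeI to the methyl-capped 2-alkyne F2. Hydrozirconation with excess Cp2Zr(H)Cl, which equilibrates zirconium to the less hindered methyl-bearing carbon, followed by iodine gives the (E)-alkenyl iodide F3. Zinc insertion into 6 (Zn, LiCl, THF) gives homogeranylzinc iodide F4. It is coupled with F3 under PdCl2(dppf) with retention to the bis-silyl ether F5. TBAF then removes both silyl groups to give 24.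

Step 7. Three things may go wrong:
- protonation of the alkenylmolybdenum intermediate may outrun stannylation
- the tin triflate may ionise the allylic or furylic C–O bonds
- the product may protodestannylate during purification

The fallback separates ring closure from metalation and uses a sulfone-stabilised anion. It sets out from 16 and comes back at 17. Tin-free molybdenum-catalysed cycloisomerisation gives the unstannylated dihydrofuran F6. Benzenesulfinic acid adds across the enol ether (CH2Cl2, rt) to the 2-(phenylsulfonyl)tetrahydrofuran F7. Its α-sulfonyl C–H, far more acidic than any furan C–H, is removed with n-BuLi at −78 °C and quenched with Bu3SnCl to the α-stannyl sulfone F8. Gentle warming with i-Pr2NEt eliminates sulfinate to give 17.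

Step 6. Facial selectivity may be poor with the α-branched enal, or slow turnover may let the uncatalysed background addition erode purity at C5. The fallback replaces asymmetric addition by resolution. It sets out from 13 and comes back at 16. Barbier propargylation (propargyl bromide, Zn, THF/aq NH4Cl) gives the C4-epimeric alkynol mixture F9. Sharpless kinetic resolution (Ti(OiPr)4, L-(+)-DIPT, TBHP, 4 Å MS, −20 °C) should consume the fast-reacting (4S)-epimer as the polar epoxy alcohol F10. The slow-reacting (4R)-allylic alcohol 16 is left to be separated by chromatography.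

Further compounds
F1 | step 8 | C5 triethylsilyl ether of alkynol 16 | C#CC[C@@H](O[Si](CC)(CC)CC)/C(C)=C/C[C@H](O[Si](C)(C)C(C)(C)C)c1ccoc1
F2 | step 8 | methyl-capped 2-alkyne | CC#CC[C@@H](O[Si](CC)(CC)CC)/C(C)=C/C[C@H](O[Si](C)(C)C(C)(C)C)c1ccoc1
F3 | step 8 | (E)-alkenyl iodide (iodine on C8, trans to C6) | I/C(C)=C/C[C@@H](O[Si](CC)(CC)CC)/C(C)=C/C[C@H](O[Si](C)(C)C(C)(C)C)c1ccoc1
F4 | step 8 | homogeranylzinc iodide | CC(C)=CCC/C(C)=C/CC[Zn]I
F5 | step 8 | C1-O-TBS, C5-O-TES bis-silyl ether of the target | CC(C)=CCC/C(C)=C/CC/C(C)=C/C[C@@H](O[Si](CC)(CC)CC)/C(C)=C/C[C@H](O[Si](C)(C)C(C)(C)C)c1ccoc1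
F6 | step 7 | unstannylated (2R)-2-alkenyl-2,3-dihydrofuran | C1=CC[C@@H](O1)/C(C)=C/C[C@H](O[Si](C)(C)C(C)(C)C)c1ccoc1
F7 | step 7 | 2-(phenylsulfonyl)tetrahydrofuran, mixture at the sulfonyl carbon | O=S(=O)(c1ccccc1)C1CC[C@@H](O1)/C(C)=C/C[C@H](O[Si](C)(C)C(C)(C)C)c1ccoc1
F8 | step 7 | α-stannyl sulfone, mixture at the sulfonyl carbon | O=S(=O)(c1ccccc1)C1([Sn](CCCC)(CCCC)CCCC)CC[C@@H](O1)/C(C)=C/C[C@H](O[Si](C)(C)C(C)(C)C)c1ccoc1
F9 | step 6 | alkynol as C4-epimeric mixture | C#CCC(O)/C(C)=C/C[C@H](O[Si](C)(C)C(C)(C)C)c1ccoc1
F10 | step 6 | (4S,5S,6S,8S)-5,6-epoxy alcohol from the (4S)-epimer | C#CC[C@H](O)[C@]1(C)O[C@H]1C[C@H](O[Si](C)(C)C(C)(C)C)c1ccoc1
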